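**Retrosynthetic overview**

1. Last cut: the secondary allylic ester (acyl C–O bond) gives (S)-1-(3,4,5-trimethoxyphenyl)prop-2-en-1-ol and (Z)-2-(angeloyloxymethyl)but-2-enoic acid. The C–O bond at the stereocentre is never broken.
2. The (S)-carbinol comes from the racemic carbinol by lipase kinetic resolution, and that from 3,4,5-trimethoxybenzaldehyde plus vinylmagnesium bromide.
3. The diester acid comes from (Z)-2-(hydroxymethyl)but-2-enoic acid by O-acylation of its alkoxide–carboxylate dianion with angelic anhydride (the angelate Z-alkene is bought).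
4. The hydroxy acid comes from (Z)-2-bromobut-2-en-1-ol (Br/Li exchange, CO2, retention), made from (Z)-2-bromobut-2-enal and crotonaldehyde. The stable enal geometry (CHO trans to CH3) becomes the required Z-acid because CHO ends as CH2O and Br as CO2H.
5. No ring is formed; the only ring is the arene bought with the aldehyde. The route is convergent (2 + 4 + 1 steps).

Assumption: the target is the (S)-ester with both trisubstituted alkenes Z, as the SMILES encodes; angelic anhydride is taken as a purchasable reagent (otherwise one operation from angelic acid).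

**Route**

Step 1
Reactants: 1 3,4,5-trimethoxybenzaldehyde
Product: 2 rac-1-(3,4,5-trimethoxyphenyl)prop-2-en-1-ol
Conditions: CH2=CHMgBr (1.2 equiv), THF, −78 to 0 °C; then H2O quench
Reagents that add atoms: vinylmagnesium bromide, C=C[Mg]Br
Why: Grignard 1,2-addition to a non-enolisable aryl aldehyde gives the vinyl carbinol, formed racemic and resolved in step 2.

Step 2
Reactants: 2 rac-1-(3,4,5-trimethoxyphenyl)prop-2-en-1-ol
Product: 3 (S)-1-(3,4,5-trimethoxyphenyl)prop-2-en-1-ol
Conditions: Novozym 435 (immobilised Candida antarctica lipase B), vinyl acetate (3 equiv), MTBE, 30 °C, run to about 55% conversion (chiral HPLC); chromatography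
Reagents that add atoms: none
Why: Lipase-catalysed kinetic resolution by enantioselective transesterification (Kazlauskas rule, aryl large and vinyl medium) acetylates the (R)-carbinol and leaves the (S)-carbinol, which sets the only stereocentre of the target.

Step 3
Reactants: 4 (E)-but-2-enal (crotonaldehyde)
Product: 6 (Z)-2-bromobut-2-enal, via rac-(2R,3S)-2,3-dibromobutanal 5 (not isolated)
Conditions: Br2 (1.05 equiv), CH2Cl2, 0 °C; then Et3N (1.3 equiv), 0 °C to rt
Reagents that add atoms: bromine, BrBr
Why: Anti bromination of the alkene followed by E1cB dehydrobromination at the acidic α-position gives the thermodynamically preferred α-bromoenal with CHO trans to CH3 (Br cis to CH3, Z).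

Step 4
Reactants: 6 (Z)-2-bromobut-2-enal
Product: 7 (Z)-2-bromobut-2-en-1-ol
Conditions: NaBH4 (1.0 equiv), CeCl3·7H2O (1.0 equiv), MeOH, 0 °C
Reagents that add atoms: none
Why: Luche 1,2-reduction delivers hydride only to the carbonyl, so the vinyl bromide and the alkene geometry are untouched.

Step 5
Reactants: 7 (Z)-2-bromobut-2-en-1-ol
Product: 9 (Z)-2-(hydroxymethyl)but-2-enoic acid, via lithium (E)-2-lithiobut-2-en-1-olate 8 (not isolated)
Conditions: t-BuLi (3.1 equiv), Et2O, −78 °C, 1 h; cannulate onto excess dry CO2 in Et2O, −78 °C to rt; 2 M HCl to pH 2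
Reagents that add atoms: carbon dioxide, O=C=O
Why: O-deprotonation then bromine–lithium exchange gives a configurationally stable O,2-dilithio allyl alcohol reagent whose carboxylation proceeds with retention, so CO2H ends up cis to CH3 (Z).

Step 6
Reactants: 9 (Z)-2-(hydroxymethyl)but-2-enoic acid; 10 angelic anhydride
Product: 12 (Z)-2-({[(Z)-2-methylbut-2-enoyl]oxy}methyl)but-2-enoic acid, via dilithium (Z)-2-(oxidomethyl)but-2-enoate 11 (not isolated)
Conditions: LiN(SiMe3)2 (2.0 equiv), THF, −78 to 0 °C; 10 (1.1 equiv), −40 to 0 °C; 1 M HCl work-up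
Reagents that add atoms: none
Why: Chemoselective O-acylation, since in the dianion the alkoxide is far more nucleophilic than the carboxylate, and acylation of a lithium alkoxide by the anhydride without a nucleophilic catalyst is a stereoconservative angeloylation (no Z to E drift to the tiglate).

Step 7
Reactants: 12 (Z)-2-({[(Z)-2-methylbut-2-enoyl]oxy}methyl)but-2-enoic acid; 3 (S)-1-(3,4,5-trimethoxyphenyl)prop-2-en-1-ol
Product: 15 (S)-1-(3,4,5-trimethoxyphenyl)prop-2-en-1-yl (Z)-2-({[(Z)-2-methylbut-2-enoyl]oxy}methyl)but-2-enoate, via acyl chloride 13 (not isolated), via lithium alkoxide 14 (not isolated)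
Conditions: 12, 1-chloro-N,N,2-trimethylprop-1-en-1-amine (1.05 equiv), CH2Cl2, 0 °C to rt, 1 h; separately 3, LiN(SiMe3)2 (1.0 equiv), THF, −78 °C; add the acyl chloride solution, −78 to −30 °C; aq NH4Cl
Reagents that add atoms: none
Why: Esterification by acylation of a lithium alkoxide with an acyl chloride made under neutral conditions keeps the carbinol C–O bond intact (S retained) and avoids nucleophilic catalysts that cause Z/E isomerisation or SN2′ loss of the angelate.

Compound 15 is the target.

**Compound list**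

1 | 3,4,5-trimethoxybenzaldehyde | COc1cc(C=O)cc(OC)c1OC | starting material
2 | rac-1-(3,4,5-trimethoxyphenyl)prop-2-en-1-ol | C=CC(O)c1cc(OC)c(OC)c(OC)c1 | intermediate
3 | (S)-1-(3,4,5-trimethoxyphenyl)prop-2-en-1-ol | C=C[C@H](O)c1cc(OC)c(OC)c(OC)c1 | intermediate
4 | (E)-but-2-enal (crotonaldehyde) | C/C=C/C=O | starting material
5 | rac-(2R,3S)-2,3-dibromobutanal (anti adduct, formed in the flask) | C[C@H](Br)[C@H](Br)C=O | intermediate
6 | (Z)-2-bromobut-2-enal | C/C=C(\Br)C=O | intermediate
7 | (Z)-2-bromobut-2-en-1-ol | C/C=C(\Br)CO | intermediate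
8 | lithium (E)-2-lithiobut-2-en-1-olate (Li cis to CH3; geometry retained, formed in the flask) | C/C=C(/CO[Li])[Li] | intermediate
9 | (Z)-2-(hydroxymethyl)but-2-enoic acid (sarracinic acid) | C/C=C(\C(=O)O)CO | intermediate
10 | angelic anhydride, (Z)-2-methylbut-2-enoic anhydride | C/C=C(/C)C(=O)OC(=O)/C(C)=C\C | starting material
11 | dilithium (Z)-2-(oxidomethyl)but-2-enoate (formed in the flask) | [Li+].[Li+].C/C=C(\C(=O)[O-])C[O-] | intermediate
12 | (Z)-2-({[(Z)-2-methylbut-2-enoyl]oxy}methyl)but-2-enoic acid | C/C=C(\C(=O)O)COC(=O)/C(C)=C\C | intermediate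
13 | (Z)-2-({[(Z)-2-methylbut-2-enoyl]oxy}methyl)but-2-enoyl chloride (formed in the flask) | C/C=C(\C(=O)Cl)COC(=O)/C(C)=C\C | intermediate
14 | lithium (S)-1-(3,4,5-trimethoxyphenyl)prop-2-en-1-olate (formed in the flask) | C=C[C@H](O[Li])c1cc(OC)c(OC)c(OC)c1 | intermediate
15 | (S)-1-(3,4,5-trimethoxyphenyl)prop-2-en-1-yl (Z)-2-({[(Z)-2-methylbut-2-enoyl]oxy}methyl)but-2-enoate | C=C[C@H](OC(=O)/C(=C\C)COC(=O)/C(C)=C\C)c1cc(OC)c(OC)c(OC)c1 | target

**Totals**

Total step count: 7 (2 for the alcohol, 4 for the acid, 1 union).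
Longest linear sequence: 5 steps (4 to 6 to 7 to 9 to 12 to 15).

**Three steps most likely to fail**

Step 5 (dianion carboxylation). The risks are competing anti-dehydrobromination of 7 to but-2-yn-1-ol, ketone formation if CO2 is locally deficient, and loss of the small water-soluble acid on extraction. The fallback sets out from 7 and comes back at 9 and replaces organolithium chemistry by carbonylation. Treating 7 with CO (3 bar), PdCl2(PPh3)2 (3 mol %) and Et3N in MeOH at 60 °C gives methyl (Z)-2-(hydroxymethyl)but-2-enoate F1. Oxidative addition of the vinyl C–Br bond to zerovalent palladium and CO insertion both go with retention and tolerate the free hydroxyl. Saponification with LiOH in THF/H2O at 0 °C and acidification then gives 9.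

Step 6 (chemoselective angeloylation of a hydroxy acid). The risks are poor solubility of dianion 11, acyl scrambling through mixed anhydrides leading to oligoesters, and partial isomerisation to the tiglate. The fallback sets out from 9 and comes back at 12 and masks the carboxyl group first. Cs2CO3 (0.55 equiv) and 4-methoxybenzyl chloride in DMF alkylate only the carboxylate and give 4-methoxybenzyl (Z)-2-(hydroxymethyl)but-2-enoate F2. LiN(SiMe3)2 (1.0 equiv) in THF at −78 °C converts it into lithium (Z)-2-{[(4-methoxybenzyl)oxy]carbonyl}but-2-en-1-olate F3. Acylation of F3 with 10 gives 4-methoxybenzyl (Z)-2-({[(Z)-2-methylbut-2-enoyl]oxy}methyl)but-2-enoate F4. TFA with anisole in CH2Cl2 at 0 °C removes the 4-methoxybenzyl ester and returns 12.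

Step 7 (final esterification). Acyl chloride 13 is a hindered, angelate-type electrophile that also carries an allylic carboxylate, so SN2′ displacement of angelate by the alkoxide and Z to E isomerisation are possible. The 1-arylallyl ester product is also sensitive to acid and heat. The fallback sets out from 9 (using 14 and 10 as in the main route) and comes back at 15 and reverses the order of the two acylations so that the angelate is put on last.

- TBSCl and imidazole in DMF convert 9 into tert-butyl(dimethyl)silyl (Z)-2-({[tert-butyl(dimethyl)silyl]oxy}methyl)but-2-enoate F5.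
- K2CO3 in MeOH/THF/H2O cleaves only the silyl ester to give (Z)-2-({[tert-butyl(dimethyl)silyl]oxy}methyl)but-2-enoic acid F6.
- 1-Chloro-N,N,2-trimethylprop-1-en-1-amine in CH2Cl2 gives (Z)-2-({[tert-butyl(dimethyl)silyl]oxy}methyl)but-2-enoyl chloride F7, which has no allylic leaving group.
- Reaction of F7 with 14 at −78 °C gives (S)-1-(3,4,5-trimethoxyphenyl)prop-2-en-1-yl (Z)-2-({[tert-butyl(dimethyl)silyl]oxy}methyl)but-2-enoate F8.
- HF·pyridine in THF at 0 °C gives (S)-1-(3,4,5-trimethoxyphenyl)prop-2-en-1-yl (Z)-2-(hydroxymethyl)but-2-enoate F9.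
- LiN(SiMe3)2 (1.0 equiv) at −78 °C gives lithium (Z)-2-({[(S)-1-(3,4,5-trimethoxyphenyl)prop-2-en-1-yl]oxy}carbonyl)but-2-en-1-olate F10, which is acylated by 10 to give 15.

**Further compounds**

F1 | step 5 | methyl (Z)-2-(hydroxymethyl)but-2-enoate | C/C=C(\C(=O)OC)CO
F2 | step 6 | 4-methoxybenzyl (Z)-2-(hydroxymethyl)but-2-enoate | C/C=C(\C(=O)OCc1ccc(OC)cc1)CO
F3 | step 6 | lithium (Z)-2-{[(4-methoxybenzyl)oxy]carbonyl}but-2-en-1-olate | C/C=C(\C(=O)OCc1ccc(OC)cc1)CO[Li]
F4 | step 6 | 4-methoxybenzyl (Z)-2-({[(Z)-2-methylbut-2-enoyl]oxy}methyl)but-2-enoate | C/C=C(\C(=O)OCc1ccc(OC)cc1)COC(=O)/C(C)=C\C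
F5 | step 7 | tert-butyl(dimethyl)silyl (Z)-2-({[tert-butyl(dimethyl)silyl]oxy}methyl)but-2-enoate | C/C=C(\C(=O)O[Si](C)(C)C(C)(C)C)CO[Si](C)(C)C(C)(C)C
F6 | step 7 | (Z)-2-({[tert-butyl(dimethyl)silyl]oxy}methyl)but-2-enoic acid | C/C=C(\C(=O)O)CO[Si](C)(C)C(C)(C)C
F7 | step 7 | (Z)-2-({[tert-butyl(dimethyl)silyl]oxy}methyl)but-2-enoyl chloride | C/C=C(\C(=O)Cl)CO[Si](C)(C)C(C)(C)C
F8 | step 7 | (S)-1-(3,4,5-trimethoxyphenyl)prop-2-en-1-yl (Z)-2-({[tert-butyl(dimethyl)silyl]oxy}methyl)but-2-enoate | C=C[C@H](OC(=O)/C(=C\C)CO[Si](C)(C)C(C)(C)C)c1cc(OC)c(OC)c(OC)c1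
F9 | step 7 | (S)-1-(3,4,5-trimethoxyphenyl)prop-2-en-1-yl (Z)-2-(hydroxymethyl)but-2-enoate | C=C[C@H](OC(=O)/C(=C\C)CO)c1cc(OC)c(OC)c(OC)c1
F10 | step 7 | lithium (Z)-2-({[(S)-1-(3,4,5-trimethoxyphenyl)prop-2-en-1-yl]oxy}carbonyl)but-2-en-1-olate | C=C[C@H](OC(=O)/C(=C\C)CO[Li])c1cc(OC)c(OC)c(OC)c1
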